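**Retrosynthetic overview**
1. No ring is formed: all four benzene rings are bought. Bonds are made in the order diaryl ether C–O, then both ArCH2–CH2Ar' bonds in one flask, then the four O–Me cleavages.
2. C–O disconnection: SNAr of phenol 1 on 4-fluorobenzaldehyde 2 gives dialdehyde 3, which carries both future benzylic carbons as CHO groups.
3. Key C–C disconnection (twofold): the bis(N-tritylhydrazone) 4 of 3 is joined to two molecules of 3-methoxybenzyl bromide 5 through the dilithio bis(azo anion) 6. Each former aldehyde carbon reacts as a carbanion (d1 alkyl-anion equivalent) with a benzylic electrophile.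
4. The bis(trityl diazene) 7 loses N2 and trityl in the same flask, so the polarity-reversing handle leaves tracelessly and the bibenzyl tetramethyl ether 8 forms directly.
5. BBr3 cleaves all four methyl ethers of 8, through boron aryloxide 9, to perrottetin F 10.

Assumption: perrottetin F has no stereocentre and no C=C bond, so "single enantiomer" is read as the single constitution given. The C=N bonds of 4 are E, and the two transient stereocentres of 7 are unassigned and destroyed in the same flask. Tritylhydrazine is treated as an auxiliary reagent used as the free base (bought as the hydrochloride, or made from trityl chloride and hydrazine hydrate; this preparation is not counted as a step).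

**Step 1**
Reactants: 1 3-hydroxy-4,5-dimethoxybenzaldehyde; 2 4-fluorobenzaldehyde (1.2 equiv)
Product: 3 3-(4-formylphenoxy)-4,5-dimethoxybenzaldehyde
Conditions: K2CO3 (2 equiv), DMF, 140 °C, 12 h
Reagents that add atoms: none
Why: SNAr (addition–elimination) of the phenoxide of 1 at C-4 of 2, where the para-formyl group stabilises the Meisenheimer intermediate and fluoride is the best leaving group; neither aldehyde is enolisable, so both survive carbonate at 140 °C.

**Step 2**
Reactants: 3 3-(4-formylphenoxy)-4,5-dimethoxybenzaldehyde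
Product: 4 3-(4-formylphenoxy)-4,5-dimethoxybenzaldehyde bis[(E)-N-tritylhydrazone]
Conditions: Ph3CNHNH2 (2.2 equiv), EtOH–THF 1:1, 4 Å MS, rt → 40 °C, 6 h, under Ar
Reagents that add atoms: tritylhydrazine NNC(c1ccccc1)(c1ccccc1)c1ccccc1
Why: Hydrazone formation by condensation of the unhindered NH2 terminus with two aryl aldehydes, giving the thermodynamic E C=N geometry; no acid is used because the N-trityl group is acid-labile.

**Step 3**
Reactants: 4 3-(4-formylphenoxy)-4,5-dimethoxybenzaldehyde bis[(E)-N-tritylhydrazone]; 5 3-methoxybenzyl bromide (2.3 equiv)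
Product: 8 1,2-dimethoxy-5-[2-(3-methoxyphenyl)ethyl]-3-[4-[2-(3-methoxyphenyl)ethyl]phenoxy]benzene (perrottetin F tetramethyl ether), via dilithio bis(azo anion) 6 (not isolated), via bis(trityl diazene) 7 (not isolated)
Conditions: n-BuLi (2.05 equiv), THF, −78 °C, 30 min; then 5, −78 → −40 °C, 2 h; then EtSH (10 equiv), −40 °C → rt, 12 h, Ar
Reagents that add atoms: none
Why: Proposed new method: twofold N–H deprotonation of 4 gives at each arm a 2-azaallyl-type azo anion whose nitrogen terminus is shielded by trityl, so SN2 attack on 5 occurs at the former aldehyde carbon to give diazene 7 (two transient, unselective stereocentres); the weak C–N=N–CPh3 unit then homolyses on warming with loss of N2, each benzylic radical takes H from EtSH and the thiyl radical is captured by the persistent trityl radical, leaving CH2–CH2; the closest known reaction type is the reductive C-alkylation of aldehyde N-tritylhydrazones through their azo anions, a traceless relative of the Corey–Seebach dithiane alkylation, here run twofold and with benzylic radicals.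

**Step 4**
Reactants: 8 1,2-dimethoxy-5-[2-(3-methoxyphenyl)ethyl]-3-[4-[2-(3-methoxyphenyl)ethyl]phenoxy]benzene
Product: 10 perrottetin F, via boron aryloxide 9 (not isolated)
Conditions: BBr3 (8 equiv), CH2Cl2, −78 °C → rt, 6 h; then H2O, 0 °C
Reagents that add atoms: none
Why: BBr3 demethylation of aryl methyl ethers (O–B coordination, then bromide SN2 at each methyl) gives the aryloxyboron species 9, which water hydrolyses to the four phenols; the diaryl ether and the bibenzyl C–C bonds are inert to BBr3.

**Compound list**
1 | 3-hydroxy-4,5-dimethoxybenzaldehyde | COc1cc(C=O)cc(O)c1OC | starting material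
2 | 4-fluorobenzaldehyde | O=Cc1ccc(F)cc1 | starting material
3 | 3-(4-formylphenoxy)-4,5-dimethoxybenzaldehyde | COc1cc(C=O)cc(Oc2ccc(C=O)cc2)c1OC | intermediate
4 | 3-(4-formylphenoxy)-4,5-dimethoxybenzaldehyde bis[(E)-N-tritylhydrazone] (both CHO now CH=N–NH–CPh3) | COc1cc(/C=N/NC(c2ccccc2)(c2ccccc2)c2ccccc2)cc(Oc2ccc(/C=N/NC(c3ccccc3)(c3ccccc3)c3ccccc3)cc2)c1OC | intermediate
5 | 3-methoxybenzyl bromide (1-(bromomethyl)-3-methoxybenzene) | COc1cccc(CBr)c1 | starting material
6 | dilithio bis(azo anion) of 4 (both N–H replaced by N–Li, charge delocalised onto the former aldehyde carbons) | COc1cc(/C=N/N([Li])C(c2ccccc2)(c2ccccc2)c2ccccc2)cc(Oc2ccc(/C=N/N([Li])C(c3ccccc3)(c3ccccc3)c3ccccc3)cc2)c1OC | intermediate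
7 | bis(trityl diazene): each former CHO carbon is CH(CH2-C6H4-3-OMe)(N=N–CPh3), E N=N, two unassigned stereocentres (diastereomer mixture) | COc1cccc(CC(/N=N/C(c2ccccc2)(c2ccccc2)c2ccccc2)c2ccc(Oc3cc(C(Cc4cccc(OC)c4)/N=N/C(c4ccccc4)(c4ccccc4)c4ccccc4)cc(OC)c3OC)cc2)c1 | intermediate
8 | 1,2-dimethoxy-5-[2-(3-methoxyphenyl)ethyl]-3-[4-[2-(3-methoxyphenyl)ethyl]phenoxy]benzene (perrottetin F tetramethyl ether) | COc1cccc(CCc2ccc(Oc3cc(CCc4cccc(OC)c4)cc(OC)c3OC)cc2)c1 | intermediate
9 | boron aryloxide of 10: 2-bromo-1,3,2-benzodioxaborole on the catechol ring, ArO–BBr2 on both outer rings | BrB(Br)Oc1cccc(CCc2ccc(Oc3cc(CCc4cccc(OB(Br)Br)c4)cc4OB(Br)Oc34)cc2)c1 | intermediate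
10 | perrottetin F, 5-[2-(3-hydroxyphenyl)ethyl]-3-[4-[2-(3-hydroxyphenyl)ethyl]phenoxy]benzene-1,2-diol | Oc1cccc(CCc2ccc(Oc3cc(CCc4cccc(O)c4)cc(O)c3O)cc2)c1 | target

**Step count and risk**
Total steps: 4. Longest linear sequence: 4 (1 + 2 → 3 → 4 → 8 → 10; bromide 5 enters in step 3).

Three steps most likely to fail:

Step 3 (highest risk). Both arms must C-alkylate rather than N-alkylate. Diazene 7 may tautomerise to the ketone hydrazone before it fragments, and the benzylic radicals may dimerise instead of taking H from the thiol. The fallback sets out from 3 and comes back at 8, at the cost of one extra step. Dialdehyde 3 is treated with 1,3-propanedithiol and BF3·OEt2 in CH2Cl2 to give 2-[4-[5-(1,3-dithian-2-yl)-2,3-dimethoxyphenoxy]phenyl]-1,3-dithiane F1. n-BuLi (2.1 equiv, THF, −78 → −20 °C) converts this into the 2,2'-dilithio bis(dithiane) F2, a twofold acyl-anion equivalent. Bromide 5 alkylates it at both carbons to give the bis[2-(3-methoxybenzyl)-1,3-dithiane] F3. Raney nickel (W-2, EtOH, reflux) then removes all four sulfurs and delivers 8.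

Step 2. The bis(tritylhydrazone) is acid-labile and air-sensitive, and both aldehydes must condense completely with a bulky, less common hydrazine. The fallback sets out from 3 and comes back at 4. Dialdehyde 3 is stirred with a large excess of hydrazine hydrate in EtOH at 0 °C → rt (the excess suppresses azine formation) to give 3-(4-formylphenoxy)-4,5-dimethoxybenzaldehyde bis[(E)-hydrazone] F4. Its terminal nitrogens are then tritylated with trityl chloride and Et3N in CH2Cl2 at 0 °C, which gives 4.

Step 1. The SNAr needs 140 °C and carbonate in the presence of two aldehydes, and the phenol carries an ortho methoxy group. The fallback sets out from 1 and comes back at 3. Phenol 1 is O-arylated at room temperature by a Chan–Lam–Evans coupling with 4-formylphenylboronic acid (Cu(OAc)2, pyridine, 4 Å MS, CH2Cl2, air). This replaces the addition–elimination at hot carbonate by an oxidative copper-mediated C–O coupling and gives 3 directly; no new intermediate is made.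

**Further compounds**
F1 | step 3 | 2-[4-[5-(1,3-dithian-2-yl)-2,3-dimethoxyphenoxy]phenyl]-1,3-dithiane | COc1cc(C2SCCCS2)cc(Oc2ccc(C3SCCCS3)cc2)c1OC
F2 | step 3 | 2,2'-dilithio derivative of F1 (both dithiane C-2 positions lithiated) | COc1cc(C2([Li])SCCCS2)cc(Oc2ccc(C3([Li])SCCCS3)cc2)c1OC
F3 | step 3 | 2-(3-methoxybenzyl)-2-[4-[2,3-dimethoxy-5-[2-(3-methoxybenzyl)-1,3-dithian-2-yl]phenoxy]phenyl]-1,3-dithiane | COc1cccc(CC2(SCCCS2)c2ccc(Oc3cc(C4(Cc5cccc(OC)c5)SCCCS4)cc(OC)c3OC)cc2)c1
F4 | step 2 | 3-(4-formylphenoxy)-4,5-dimethoxybenzaldehyde bis[(E)-hydrazone] | COc1cc(/C=N/N)cc(Oc2ccc(/C=N/N)cc2)c1OC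
F0 | step 1 | none | none
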